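## The problem

Compound 10 is a linear tridepside. Three benzoate rings are joined head to tail by two aryl ester bonds: the carbonyl of ring A (2-hydroxy-4,5-dimethoxy-6-methylbenzoyl) acylates O4 of ring B, the carbonyl of ring B acylates O4 of ring C, and ring C keeps a free carboxyl group. There is no stereocentre, so the task is one of regiochemistry and chemoselectivity among eleven oxygen atoms. On every ring the carbonyl-bearing carbon C1 sits between a hydroxyl group at C2 and a methyl group at C6. A conventional assembly therefore has to couple three hindered 2,6-disubstituted acids and mask each C2 phenol and the ring C acid while the chain grows. The two aryl ester bonds are the fragile part: hydroxide, alkoxides and amines cleave or transpose them, the ortho-hydroxy acid of ring C decarboxylates on heating, and the dimethoxylated ring A is easily oxidised. The last protecting group must therefore leave under near-neutral, non-nucleophilic conditions. The feature that invites a short route is the uniform substitution next to each carbonyl: because C6 carries CH3 on rings A, B and C, each of the three carbonyl groups of the corresponding deoxy compound has exactly one ortho C-H, the C2-H of its own ring. A carbonyl-directed C-H oxygenation can thus place each phenol at only one site per ring, and in ring A that site is also para to the C5 methoxy group.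

## Retrosynthesis

**10 to 9.** The first cut is the alkyl C-O bond of a 2,2,2-trichloroethyl ester on the ring C carboxyl group. A simple alkyl ester could not be hydrolysed beside two aryl esters, and acid-labile or oxidisable esters would not survive the medium in which the phenols are installed. The trichloroethyl group is inert to acid and oxidants and leaves by reductive fragmentation with zinc, which touches neither the depside bonds nor the phenols. Precursor 9 differs from 10 only in this group, and the forward step need be no more than a mild reduction.

**9 to 7 (through 8).** The three C2-O bonds of rings A, B and C are cut together, leading back to the tris-deoxy tridepside 7.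
- Against the neighbours: bringing each phenol in with its building block makes every acid 2,6-disubstituted and every phenol in need of protection. The threefold cut rests on one structural fact, CH3 at C6 of every ring, which makes the three sites alike: each is the sole C-H ortho to an ester carbonyl.
- Simplification: 7 has no phenol, no stereocentre and no doubly ortho-substituted acyl group.
- Demands on the forward reaction: three carbonyl-directed oxygenations on one molecule, metalation of the acyl ring and not the aryloxy ring of each aryl ester, and survival of ring A and of both depside bonds.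
- Ruthenium is preferred to palladium because divalent ruthenium favours the five-membered chelate on the acyl side. The phenols should emerge masked as the tris(trifluoroacetate) 8, which aqueous work-up converts into 9.

**7 to 6 and 3.** The B-C aryl ester is cut at its acyl C-O bond, giving the didepside acid 6 and the phenol 3. Cutting the A-B ester first would require a phenol protecting group on a B-C fragment. In the chosen order the only nucleophile ever present is the phenol of 3, and the only mask is the trichloroethyl ester. Acid 6 has a single ortho substituent and 3 is an unhindered phenol, so the forward step is an ordinary carbodiimide esterification.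

**6 to 5 to 3 and 4.** Acid 6 is the trichloroethyl ester 5 after reductive unmasking, and 5 is cut at the A-B aryl ester into the same phenol 3 and the dimethoxytoluic acid 4. Compound 3 thus serves twice: as ring B with a temporary carboxyl mask and as ring C with the mask that stays to the end. The forward reactions are the same esterification and the same zinc fragmentation used elsewhere.

**3 to 1 and 2.** The alkyl ester bond of 3 is cut to the hydroxy acid 1 and the alcohol 2. Acid catalysis is asked to esterify the carboxyl group and leave the phenol alone, which is the normal behaviour of phenols under Fischer conditions.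

## Roads not taken

**Alternative 1:** Michael-Dieckmann construction of ring A.
- Cut: the C1-C6 and C3-C4 bonds of ring A, so that the ring is made from tert-butyl acetoacetate A1 and methyl (Z)-2-methoxybut-2-enoate A2.
- Forward key step: the central carbon of A1 adds to the β-carbon of A2, and the terminal methyl carbon of A1 then closes on the methyl ester. This gives the cyclohexanedione A3 (racemic; its three stereocentres vanish on aromatisation). Dehydrogenation would give the resorcinol ester A4; methylation of its unchelated 4-OH and ester cleavage would give the ring A acid with the C2 phenol in place.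
- Merits: every substituent of ring A is fixed by construction, no oxidant meets the finished electron-rich ring, and the selective 4-O-methylation rests on the chelation of the 2-OH.
- Weak points: A2 is a β-alkyl α-alkoxy acrylate and hence a reluctant Michael acceptor. A3 is one elimination away from an aromatic ring, so loss of the C5 methoxy group to give A5 competes with the dehydrogenation that must keep it. The sequence serves ring A only: rings B and C must still come from protected dihydroxytoluate units, three 2,6-disubstituted acids must still be coupled, and the protecting groups removed, well over a dozen steps in all.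
- Comparison: on certainty of oxygen placement and on the safety of ring A this road is better. The chosen plan sets against it six steps, no phenol protecting group and couplings of mono-ortho-substituted acids only, at the price of one untested oxidation.

**Alternative 2:** Danheiser benzannulation of ring B onto ring C.
- Cut: four bonds of ring B (C5-C6, C2-C3, C4-C5, C1-C2), leading to the diazoketone A6, an aryl (E)-5-diazo-3-methyl-4-oxopent-2-enoate whose aryl group is the benzyl-protected ring C, and triisopropylsiloxyacetylene A7.
- Forward key step: photochemical Wolff rearrangement of A6 gives a vinylketene; [2+2] addition of A7, 4π ring opening, 6π closure and tautomerisation give the didepside A8, with the 2-OH of ring B free and its 4-O silylated. The E geometry of A6 places the ester on the outside of the closing triene.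
- Merits: the regiochemistry of ring B is built in, its two oxygens arrive differentiated, and the B-C ester exists before ring B does, so one hindered coupling is avoided.
- Weak points: A6 requires a regiodifferentiated half ester, a diazoalkane acylation and a photolysis, and A7 must be prepared. Ring C must first be made as a protected unit with a free 4-OH. Ring A with its C2 oxygen must be made separately and coupled as a hindered acid. The effort builds the simplest of the three rings.
- Comparison: this road is firmer on regiochemistry and ends with a mild hydrogenolysis. The chosen plan answers with fewer than half the steps and no diazo or photochemical operation, but carries the greater single risk.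

**Alternative 3:** Aryne methylation-carboxylation for the dihydroxytoluate units.
- Cut: the C6-CH3 and C1-COOH bonds of rings B and C, leading to the bromo iodide A9.
- Forward key step: the 3,5-bis(benzyloxy)aryne released from A9 takes up MeMgCl A10 at the carbon remote from the neighbouring benzyloxy group, and the arylmagnesium formed next to that group is trapped by CO2 A11 to give the acid A12.
- Merits: the alkoxy group steers the addition, two C-C bonds form in one flask, and A12 could serve both rings B and C.
- Weak points: A9 itself takes several steps. A12 has both phenols benzylated, and the 4-O must then be freed selectively although Lewis acids prefer to cleave the chelating 2-O ether. Ring A is not addressed. The hindered couplings and the final deprotection remain.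
- Comparison: each operation has closer precedent than the chosen key step, and the end game is neutral. The chosen plan is far shorter and needs no phenol protection; it cannot claim the same certainty.

Key step: step 5

Remarks on the chemistry:
- Acid 4 is assumed to be a catalogue compound, like 1 and 2.
- Ring positions are numbered as in the target for all compounds (C1 carbonyl-bearing, C2 the carbon to be hydroxylated, C6 methyl-bearing); systematic names of the deoxy compounds use their own locants.

## Route

Step 1
Reactants: 1 4-hydroxy-2-methylbenzoic acid; 2 2,2,2-trichloroethanol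
Product: 3 2,2,2-trichloroethyl 4-hydroxy-2-methylbenzoate
Conditions: 2 (3 equiv), p-TsOH·H2O (cat.), toluene, reflux, Dean-Stark trap
Reagents that add atoms: none
Why: Fischer esterification; acid catalysis esterifies the carboxyl group but not the phenol, and azeotropic removal of water should drive the weakly nucleophilic alcohol to conversion.

Step 2
Reactants: 3 2,2,2-trichloroethyl 4-hydroxy-2-methylbenzoate; 4 3,4-dimethoxy-2-methylbenzoic acid
Product: 5 2,2,2-trichloroethyl 4-[(3,4-dimethoxy-2-methylbenzoyl)oxy]-2-methylbenzoate (A-B didepside ester)
Conditions: DCC, DMAP (cat.), CH2Cl2, 0 °C to rt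
Reagents that add atoms: none
Why: Steglich esterification; acid 4 has one ortho substituent only, so its acylpyridinium should be taken by the unhindered phenol of 3, whose own carboxyl group is masked and cannot self-condense.

Step 3
Reactants: 5 2,2,2-trichloroethyl 4-[(3,4-dimethoxy-2-methylbenzoyl)oxy]-2-methylbenzoate
Product: 6 4-[(3,4-dimethoxy-2-methylbenzoyl)oxy]-2-methylbenzoic acid (A-B didepside acid)
Conditions: Zn dust, AcOH/THF, rt
Reagents that add atoms: none
Why: Reductive fragmentation of a 2,2,2-trichloroethyl ester (electron transfer to a C-Cl bond, then β-elimination of the carboxylate); the conditions are non-nucleophilic, so the aryl ester should stay intact.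

Step 4
Reactants: 6 4-[(3,4-dimethoxy-2-methylbenzoyl)oxy]-2-methylbenzoic acid; 3 2,2,2-trichloroethyl 4-hydroxy-2-methylbenzoate
Product: 7 2,2,2-trichloroethyl 4-{[4-(3,4-dimethoxy-2-methylbenzoyl)oxy-2-methylbenzoyl]oxy}-2-methylbenzoate (tris-deoxy tridepside ester)
Conditions: DCC, DMAP (cat.), CH2Cl2, 0 °C to rt
Reagents that add atoms: none
Why: Second Steglich esterification with the same phenol 3; the activated acid again has a single ortho substituent, and a catalytic amount of DMAP at room temperature should not disturb the existing aryl ester.

Step 5
Reactants: 7 2,2,2-trichloroethyl 4-{[4-(3,4-dimethoxy-2-methylbenzoyl)oxy-2-methylbenzoyl]oxy}-2-methylbenzoate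
Product: 9 2,2,2-trichloroethyl 2-hydroxy-4-{[2-hydroxy-4-(2-hydroxy-4,5-dimethoxy-6-methylbenzoyl)oxy-6-methylbenzoyl]oxy}-6-methylbenzoate, via tris-O-trifluoroacetyl tridepside ester 8 (not isolated)
Conditions: [RuCl2(p-cymene)]2 (10 mol %), PhI(OCOCF3)2 (4 equiv), CF3CO2H/(CF3CO)2O, 80 °C; then H2O/MeCN, rt
Reagents that add atoms: [bis(trifluoroacetoxy)iodo]benzene, O=C(OI(OC(=O)C(F)(F)F)c1ccccc1)C(F)(F)F; trifluoroacetic acid, OC(=O)C(F)(F)F (together the trifluoroacetate pool that supplies the three new oxygen atoms)
Why: Proposed new method: each of the three ester carbonyls should bind the divalent ruthenium species Ru(OCOCF3)2(p-cymene) formed in the medium, and trifluoroacetate-assisted metalation should then give a five-membered ruthenacycle at C2-H, the only free position ortho to that carbonyl because C6 carries CH3. PhI(OCOCF3)2 oxidises the ruthenacycle to tetravalent ruthenium, and C-O reductive elimination releases the aryl trifluoroacetate and returns divalent ruthenium; three such cycles should convert 7 into 8, which the aqueous work-up hydrolyses to 9. The closest known reaction type is the single ester-directed ortho C-H hydroxylation of alkyl benzoates under these conditions, so the trichloroethyl ester of ring C is on known ground, while direction by the two aryl ester carbonyls and the threefold course are new. No ring is closed, the ruthenacycles being transient, and no stereocentre is formed. The selectivity needed is acyl-side over aryloxy-side metalation at each aryl ester; it is expected from the preference of divalent ruthenium for the planar five-membered chelate, as reported for N-aryl benzamides, which ruthenium oxygenates on the benzoyl ring, and from the position of the aryloxy-ring C-H bonds meta to an ester and, at C5, next to CH3. In ring A the C2-H is also para to the C5 methoxy group, so directed and innate reactivity point to the same carbon. The excess (CF3CO)2O should keep each new phenol as its trifluoroacetate, which protects it from oxidation to a quinone, prevents salicylate chelation of the catalyst and deactivates the oxidised ring. Partly oxidised material keeps the same directing groups and can be resubmitted.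

Step 6
Reactants: 9 2,2,2-trichloroethyl 2-hydroxy-4-{[2-hydroxy-4-(2-hydroxy-4,5-dimethoxy-6-methylbenzoyl)oxy-6-methylbenzoyl]oxy}-6-methylbenzoate
Product: 10 2-hydroxy-4-{[2-hydroxy-4-(2-hydroxy-4,5-dimethoxy-6-methylbenzoyl)oxy-6-methylbenzoyl]oxy}-6-methylbenzoic acid (CNP0139469.0)
Conditions: Zn dust, AcOH/THF, rt; dilute aq. HCl work-up
Reagents that add atoms: none
Why: Reductive fragmentation of the trichloroethyl ester as in step 3; no nucleophile or base is present, so the two salicylate-type depside bonds and the three phenols should be untouched, and the acidic work-up breaks zinc chelates of the product.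

## Compound list

1 | 4-hydroxy-2-methylbenzoic acid | Cc1cc(O)ccc1C(=O)O | starting material
2 | 2,2,2-trichloroethanol | OCC(Cl)(Cl)Cl | starting material
3 | 2,2,2-trichloroethyl 4-hydroxy-2-methylbenzoate | Cc1cc(O)ccc1C(=O)OCC(Cl)(Cl)Cl | intermediate
4 | 3,4-dimethoxy-2-methylbenzoic acid | COc1ccc(C(=O)O)c(C)c1OC | starting material
5 | 2,2,2-trichloroethyl 4-[(3,4-dimethoxy-2-methylbenzoyl)oxy]-2-methylbenzoate | COc1ccc(C(=O)Oc2ccc(C(=O)OCC(Cl)(Cl)Cl)c(C)c2)c(C)c1OC | intermediate
6 | 4-[(3,4-dimethoxy-2-methylbenzoyl)oxy]-2-methylbenzoic acid | COc1ccc(C(=O)Oc2ccc(C(=O)O)c(C)c2)c(C)c1OC | intermediate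
7 | 2,2,2-trichloroethyl 4-{[4-(3,4-dimethoxy-2-methylbenzoyl)oxy-2-methylbenzoyl]oxy}-2-methylbenzoate | COc1ccc(C(=O)Oc2ccc(C(=O)Oc3ccc(C(=O)OCC(Cl)(Cl)Cl)c(C)c3)c(C)c2)c(C)c1OC | intermediate
8 | tris(trifluoroacetate) of 9 at the C2 oxygens of rings A, B and C (not isolated) | COc1cc(OC(=O)C(F)(F)F)c(C(=O)Oc2cc(C)c(C(=O)Oc3cc(C)c(C(=O)OCC(Cl)(Cl)Cl)c(OC(=O)C(F)(F)F)c3)c(OC(=O)C(F)(F)F)c2)c(C)c1OC | intermediate
9 | 2,2,2-trichloroethyl 2-hydroxy-4-{[2-hydroxy-4-(2-hydroxy-4,5-dimethoxy-6-methylbenzoyl)oxy-6-methylbenzoyl]oxy}-6-methylbenzoate | COc1cc(O)c(C(=O)Oc2cc(C)c(C(=O)Oc3cc(C)c(C(=O)OCC(Cl)(Cl)Cl)c(O)c3)c(O)c2)c(C)c1OC | intermediate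
10 | 2-hydroxy-4-{[2-hydroxy-4-(2-hydroxy-4,5-dimethoxy-6-methylbenzoyl)oxy-6-methylbenzoyl]oxy}-6-methylbenzoic acid | COc1cc(O)c(C(=O)Oc2cc(C)c(C(=O)Oc3cc(C)c(C(=O)O)c(O)c3)c(O)c2)c(C)c1OC | target

## Step count and risks

Total step count: 6. Longest linear sequence: 6 (steps 1 to 6; phenol 3 enters twice).

**Step 5 (key step, proposed new method).**
- What may go wrong:
  - Turnover may stop short of three oxygenations, because aryl and trichloroethyl ester carbonyls are weak donors.
  - Metalation may go through the six-membered chelate onto the aryloxy ring, most plausibly at the unhindered C3-H of ring B or C before that ring's C2 is oxidised.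
  - The oxidant may attack the dimethoxylated ring A or its methyl group without direction.
  - The depside bonds may undergo acid-promoted acyl exchange in the hot acid/anhydride medium.
- Fallback (sets out from 4, 2 and 3, returns at 9): the oxygenation is moved to the monomers, where the directing group is a plain alkyl ester and the single ester-directed hydroxylation is known, and the chain is then assembled by the classical carbodiimide condensation that tolerates hydrogen-bonded ortho phenols.
  - Acid 4 is esterified with 2 (DCC, DMAP) to 2,2,2-trichloroethyl 3,4-dimethoxy-2-methylbenzoate F1.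
  - F1 is hydroxylated under the conditions of step 5 to 2,2,2-trichloroethyl 2-hydroxy-4,5-dimethoxy-6-methylbenzoate F2, and Zn in AcOH frees 2-hydroxy-4,5-dimethoxy-6-methylbenzoic acid F3.
  - Phenol 3, trifluoroacetylated at O4 in the medium, is hydroxylated in the same way to 2,2,2-trichloroethyl 2,4-dihydroxy-6-methylbenzoate F4.
  - DCC condensation of F3 with F4 should acylate the free 4-OH of F4 in preference to the chelated 2-OH, giving 2,2,2-trichloroethyl 2-hydroxy-4-[(2-hydroxy-4,5-dimethoxy-6-methylbenzoyl)oxy]-6-methylbenzoate F5.
  - Zn in AcOH gives 2-hydroxy-4-[(2-hydroxy-4,5-dimethoxy-6-methylbenzoyl)oxy]-6-methylbenzoic acid F6, and a second DCC condensation with F4 gives 9, from which step 6 follows.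

**Step 1.**
- What may go wrong: conversion may be slow, because trichloroethanol is a poor nucleophile and the para-hydroxyl group lowers the electrophilicity of the protonated acid; prolonged heating invites self-esterification of the hydroxy acid to oligomers.
- Fallback (sets out from 1, returns at 3): the phenol is masked and the ester is made by carbodiimide activation.
  - Compound 1 is bis-silylated (TBSCl, imidazole, DMF) to tert-butyldimethylsilyl 4-(tert-butyldimethylsilyloxy)-2-methylbenzoate F7.
  - The silyl ester of F7 is hydrolysed on work-up (AcOH, THF, H2O) to 4-(tert-butyldimethylsilyloxy)-2-methylbenzoic acid F8.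
  - Steglich esterification with 2 gives 2,2,2-trichloroethyl 4-(tert-butyldimethylsilyloxy)-2-methylbenzoate F9, and buffered fluoride (Bu4NF, AcOH, THF, 0 °C) returns 3.

**Step 4.**
- What may go wrong: the O-acylisourea of the larger acid 6 may rearrange to the N-acylurea if the phenol attacks slowly, and DMAP may transfer the acyl group of the aryl ester already present in 6, scrambling the chain.
- Fallback (sets out from 1, 3 and 4, returns at 7; steps 2 and 3 are then not needed): the order of assembly is reversed so that no acid carrying an aryl ester is ever activated.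
  - 4-(tert-Butyldimethylsilyloxy)-2-methylbenzoic acid F8, made from 1 as above, is condensed with 3 (DCC, DMAP) to 2,2,2-trichloroethyl 4-{[4-(tert-butyldimethylsilyloxy)-2-methylbenzoyl]oxy}-2-methylbenzoate F10.
  - Buffered fluoride gives 2,2,2-trichloroethyl 4-[(4-hydroxy-2-methylbenzoyl)oxy]-2-methylbenzoate F11, which is acylated with 4 (DCC, DMAP) to give 7.

**Step 6.**
- What may go wrong: the fragmentation may stall after partial hydrodechlorination of the CCl3 group. Long contact with zinc salts in acid may cause acyl migration or cleavage at the salicylate-type ester bonds, or decarboxylation of the liberated ortho-hydroxy acid.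
- Fallback (sets out from 1 and 6, returns at 10): the terminal mask is changed to one removed by neutral hydrogenolysis. This presupposes that the oxygenation of step 5 has been reduced to practice.
  - Compound 1 is alkylated at the carboxylate (4-nitrobenzyl bromide, KHCO3, DMF) to 4-nitrobenzyl 4-hydroxy-2-methylbenzoate F12.
  - Condensation with 6 as in step 4 gives 4-nitrobenzyl 4-{[4-(3,4-dimethoxy-2-methylbenzoyl)oxy-2-methylbenzoyl]oxy}-2-methylbenzoate F13; the nitrobenzyl group is electron-poor and should resist both the acid and the oxidant.
  - Oxygenation as in step 5 gives 4-nitrobenzyl 2-hydroxy-4-{[2-hydroxy-4-(2-hydroxy-4,5-dimethoxy-6-methylbenzoyl)oxy-6-methylbenzoyl]oxy}-6-methylbenzoate F14, and hydrogenolysis (H2, Pd/C, EtOAc, rt) delivers 10.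

## Further compounds

F1 | step 5 | 2,2,2-trichloroethyl 3,4-dimethoxy-2-methylbenzoate | COc1ccc(C(=O)OCC(Cl)(Cl)Cl)c(C)c1OC
F2 | step 5 | 2,2,2-trichloroethyl 2-hydroxy-4,5-dimethoxy-6-methylbenzoate | COc1cc(O)c(C(=O)OCC(Cl)(Cl)Cl)c(C)c1OC
F3 | step 5 | 2-hydroxy-4,5-dimethoxy-6-methylbenzoic acid | COc1cc(O)c(C(=O)O)c(C)c1OC
F4 | step 5 | 2,2,2-trichloroethyl 2,4-dihydroxy-6-methylbenzoate | Cc1cc(O)cc(O)c1C(=O)OCC(Cl)(Cl)Cl
F5 | step 5 | 2,2,2-trichloroethyl 2-hydroxy-4-[(2-hydroxy-4,5-dimethoxy-6-methylbenzoyl)oxy]-6-methylbenzoate | COc1cc(O)c(C(=O)Oc2cc(C)c(C(=O)OCC(Cl)(Cl)Cl)c(O)c2)c(C)c1OC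
F6 | step 5 | 2-hydroxy-4-[(2-hydroxy-4,5-dimethoxy-6-methylbenzoyl)oxy]-6-methylbenzoic acid | COc1cc(O)c(C(=O)Oc2cc(C)c(C(=O)O)c(O)c2)c(C)c1OC
F7 | step 1 | tert-butyldimethylsilyl 4-(tert-butyldimethylsilyloxy)-2-methylbenzoate | Cc1cc(O[Si](C)(C)C(C)(C)C)ccc1C(=O)O[Si](C)(C)C(C)(C)C
F8 | step 1 | 4-(tert-butyldimethylsilyloxy)-2-methylbenzoic acid | Cc1cc(O[Si](C)(C)C(C)(C)C)ccc1C(=O)O
F9 | step 1 | 2,2,2-trichloroethyl 4-(tert-butyldimethylsilyloxy)-2-methylbenzoate | Cc1cc(O[Si](C)(C)C(C)(C)C)ccc1C(=O)OCC(Cl)(Cl)Cl
F10 | step 4 | 2,2,2-trichloroethyl 4-{[4-(tert-butyldimethylsilyloxy)-2-methylbenzoyl]oxy}-2-methylbenzoate | Cc1cc(O[Si](C)(C)C(C)(C)C)ccc1C(=O)Oc1ccc(C(=O)OCC(Cl)(Cl)Cl)c(C)c1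
F11 | step 4 | 2,2,2-trichloroethyl 4-[(4-hydroxy-2-methylbenzoyl)oxy]-2-methylbenzoate | Cc1cc(O)ccc1C(=O)Oc1ccc(C(=O)OCC(Cl)(Cl)Cl)c(C)c1
F12 | step 6 | 4-nitrobenzyl 4-hydroxy-2-methylbenzoate | Cc1cc(O)ccc1C(=O)OCc1ccc([N+](=O)[O-])cc1
F13 | step 6 | 4-nitrobenzyl 4-{[4-(3,4-dimethoxy-2-methylbenzoyl)oxy-2-methylbenzoyl]oxy}-2-methylbenzoate | COc1ccc(C(=O)Oc2ccc(C(=O)Oc3ccc(C(=O)OCc4ccc([N+](=O)[O-])cc4)c(C)c3)c(C)c2)c(C)c1OC
F14 | step 6 | 4-nitrobenzyl 2-hydroxy-4-{[2-hydroxy-4-(2-hydroxy-4,5-dimethoxy-6-methylbenzoyl)oxy-6-methylbenzoyl]oxy}-6-methylbenzoate | COc1cc(O)c(C(=O)Oc2cc(C)c(C(=O)Oc3cc(C)c(C(=O)OCc4ccc([N+](=O)[O-])cc4)c(O)c3)c(O)c2)c(C)c1OC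
A1 | alternative 1 | tert-butyl acetoacetate | CC(=O)CC(=O)OC(C)(C)C
A2 | alternative 1 | methyl (Z)-2-methoxybut-2-enoate | C/C=C(\OC)C(=O)OC
A3 | alternative 1 | tert-butyl 5-methoxy-6-methyl-2,4-dioxocyclohexane-1-carboxylate (racemic, all-trans isomer drawn) | CC(C)(C)OC(=O)[C@H]1C(=O)CC(=O)[C@@H](OC)[C@@H]1C
A4 | alternative 1 | tert-butyl 2,4-dihydroxy-5-methoxy-6-methylbenzoate | COc1c(O)cc(O)c(C(=O)OC(C)(C)C)c1C
A5 | alternative 1 | tert-butyl 2,4-dihydroxy-6-methylbenzoate | Cc1cc(O)cc(O)c1C(=O)OC(C)(C)C
A6 | alternative 2 | 3-(benzyloxy)-4-[(benzyloxy)carbonyl]-5-methylphenyl (E)-5-diazo-3-methyl-4-oxopent-2-enoate | O=C(C=[N+]=[N-])/C(C)=C/C(=O)Oc1cc(C)c(C(=O)OCc2ccccc2)c(OCc2ccccc2)c1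
A7 | alternative 2 | triisopropylsiloxyacetylene | C#CO[Si](C(C)C)(C(C)C)C(C)C
A8 | alternative 2 | benzyl 2-(benzyloxy)-4-{[2-hydroxy-6-methyl-4-(triisopropylsilyloxy)benzoyl]oxy}-6-methylbenzoate | Cc1cc(O[Si](C(C)C)(C(C)C)C(C)C)cc(O)c1C(=O)Oc1cc(C)c(C(=O)OCc2ccccc2)c(OCc2ccccc2)c1
A9 | alternative 3 | 1,5-bis(benzyloxy)-3-bromo-2-iodobenzene | Brc1cc(OCc2ccccc2)cc(OCc2ccccc2)c1I
A10 | alternative 3 | methylmagnesium chloride | C[Mg]Cl
A11 | alternative 3 | carbon dioxide | O=C=O
A12 | alternative 3 | 2,4-bis(benzyloxy)-6-methylbenzoic acid | Cc1cc(OCc2ccccc2)cc(OCc2ccccc2)c1C(=O)O
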